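Locants follow the spiro[5.5]undecane (chamigrane) frame: ring B is C1–C5, C6 is the spiro atom, ring A is C7–C11, and C14 is the methylidene carbon on C7. The acyclic fragment keeps the same locants. Assumption: the sense of induction of the Schiff-base ligand in step 4 is assigned in a pilot run, and the antipode that gives (2S,3S)-5 is used.

## Analysis of the target

- Target 16 is a spiro[5.5]undecane. Ring A (C6–C11) carries the C7 methylidene (C14), the doubly allylic C8 carbinol, the C9=C10 vinyl bromide and the C11 gem-dimethyl group. Ring B (C1–C6) carries the C2 secondary bromide and the C3 tertiary chloride with its methyl group.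
- There are four stereocentres: C2 (S), C3 (S), the quaternary spiro carbon C6 (S) and C8 (R).
- In the chair of ring B, bromine and chlorine are trans and both equatorial, the C3 methyl is axial, C11 is equatorial and cis to bromine, and C7 is axial. The C8 hydroxyl lies on the face of ring A that carries C5.
- Sensitive sites are the tertiary chloride next to a bromide (ionisation with bromine participation, elimination), the C8 alcohol between two alkenes (ionisation, allylic transposition) and the vinyl bromide.
- The first difficulty is the fully substituted C6 next to the fully substituted C11.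
- The second is the halogen pattern. Anti addition of bromine and chloride to a C2=C3 alkene of a finished spirocycle opens the bromonium ion diaxially. Bromine then becomes axial and syn to the axial C6 substituent, which will be C7 rather than the bulky C11. That gives bromine cis to C7, the opposite of the relation needed.
- The strategy rests on one feature: ring B is two methylene arms, C1 and C5, on C6, with the C2–Br and C3–Cl stereocentres between them. An enantiopure acyclic C1–C5 piece with a leaving group at each end can therefore be stitched onto C6 of a ring A precursor in which C6 is the only enolisable carbon.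

## Retrosynthetic reasoning

**16 ⇒ 15.** The C8–H bond is cut first. The C8 carbinol sits between the C7 methylidene and the C9=C10 vinyl bromide and would not survive the skeleton-building steps, so it is kept as the ketone of dienone 15 until the end. The forward step must add hydride 1,2 and from the face of ring A that carries C1. The two arms on C6 differ only from C2 onward, so the substrate offers little bias and a chiral reducing catalyst has to choose the face.

**15 ⇒ 14.** The C10–Br bond and the C8 carbonyl are traced back to vinylogous ester 14 (C8–OMe, C8=C9, C10=O). Activation of the C10 carbonyl oxygen, addition of bromide at C10 and loss of the O-methyl group exchange the two functions in one operation. The position of the methyl ether fixes which carbon is brominated, which a free 1,3-diketone would not do. The forward step must run without strong protic acid because of the C3 chloride.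

**14 ⇒ 13.** The C7=C14 bond is cut to the C7 ketone of ene-dione 13. The two carbonyls of 13 differ in kind: C7 is a ketone beside the α-methoxy alkene, C10 is the much less electrophilic carbonyl of a vinylogous ester. A carbonyl methylenation can therefore be directed to C7, provided the reagent is non-basic and spares the halides.

**13 ⇒ 11 + 8.** Both bonds from C6 into ring B, C6–C5 and C6–C1, are cut. This removes the quaternary centre and all of ring B at once. It leaves ene-dione 11, whose C6 methylene is the only acidic position (C11 is quaternary, C9 is vinylic), and the 1,5-dielectrophile 8. Cutting here, and not inside ring B, lets C2 and C3 be made on an open chain where anti addition has no ring conformation to fight, and turns them into the control element for C6. The forward reaction needs two SN2 alkylations at C6, the second closing a six-membered ring onto the hindered C1, without elimination of the halides.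

**8 ⇒ 7 ⇒ 6 ⇒ 5.** The leaving groups are taken back to hydroxyls. The C1 triflate is made last because it is the most reactive function. The C5 iodide comes from diol 6, in which C1–OH is held back by the bromine on C2 and the fully substituted C3 behind it. The diol comes from silyl ether 5, so the C5 oxygen stays masked while the halogens are introduced.

**5 ⇒ 4.** The C2–Br and C3–Cl bonds are cut together to the (Z)-alkene of allylic alcohol 4. Anti addition across a (Z)-alkene gives the (2S,3S)/(2R,3R) pair, chloride goes to the tertiary C3, and the free C1 hydroxyl is the handle by which a chiral titanium catalyst selects one alkene face. The homoallylic oxygen must be silylated so that only one alkoxide binds titanium.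

**4 ⇒ 3 ⇒ 2 ⇒ 1.** The C1 alcohol is taken back to ester 3, the C3–methyl bond to ynoate 2, and the C1–C2 bond to alkyne 1. Syn addition of a methyl cuprate to 2 sets the (Z) geometry under kinetic control. The C5 oxygen is differentiated from C1 from the first step on, which a free pentenediol with two primary hydroxyls would not allow.

**11 ⇒ 10 ⇒ 9.** The C7 carbonyl of 11 is cut back to the allylic methylene of vinylogous ester 10, and the methyl enol ether to dione 9. O-Methylation at the carbonyl remote from the gem-dimethyl group decides early which oxygen becomes the C8 carbonyl and which carbon (C10) later takes the bromide.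

## Alternatives that were turned down

Alternative 1: The C6–C11 bond of ring A is disconnected in a polyene-type cyclisation.
- Forward key step: a Lewis acid opens the terminal epoxide A2 at its fully substituted carbon C11. The tetrasubstituted C6=C7 alkene attacks through C6, ring A closes, and the C7 cation loses a C14 proton to give A1.
- For: the quaternary carbon, ring A and the C7 methylidene arise in one step from a fifteen-carbon chain, and the C10 oxygen of A1 is the right handle for the vinyl bromide. In skeletal bonds formed per step it is stronger than the chosen route.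
- Against: C6 is set by the geometry of a tetrasubstituted alkene that is hard to obtain pure, and C8 still needs an allylic oxidation. Above all, the halogens would have to be added late to the C2=C3 alkene of A1, in competition with the C7 methylidene. Diaxial opening there puts bromine syn to C7 and trans to C11, the wrong relation to C6.
- Comparison: the chosen route gives up the cascade. In its place it offers a bromochloride whose configuration is fixed on an open chain and then directs C6.

Alternative 2: The C7–C8 bond of ring A is disconnected.
- Forward key step: a zerovalent nickel–carbene catalyst and a trialkylsilane couple the alkyne and aldehyde ends of ynal A4. Ring A closes to A3 with the C7 methylidene and the silylated C8 carbinol in place.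
- For: on the C7/C8 array it is as strong as or stronger than the chosen route, which needs three steps from 13 for the same array and sets C8 only at the end.
- Against: A3 has ring B as a bare C1=C2 cyclohexene. The C3 methyl group, the C3 chloride and the C2 bromide all remain to be introduced on the finished spirocycle, with the same diaxial-addition problem and several changes of oxidation level. The C10 ketal must still become a vinyl bromide next to C11, and the quaternary C6 of A4 has to be made enantioselectively beforehand by other means.
- Comparison: the chosen route delivers ring B complete in one step and accepts a longer end game in ring A.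

Alternative 3: C6–C5 and C1=C2 are disconnected in a Robinson-type spiroannulation.
- Forward key step: a cinchona-derived primary-amine thiourea adds C6 of formyl ene-dione A6 to enone A7. Aldol condensation of the new methyl ketone onto the formyl carbon (C1) closes ring B to give A5.
- For: C6 is set by a catalytic Michael addition of a well-understood type on a doubly activated, mildly basic nucleophile. This is safer than the enolate chemistry of the chosen key step, and ring A is the same ene-dione as in 11.
- Against: ring B arrives as a cyclohexenone. The C3 methyl, C3 chloride and C2 bromide must be built from the C3 ketone and the C1=C2 alkene by carbonyl addition, substitution at a tertiary carbinol and bromination. None of these controls C2/C3 relative to C6, and two further carbonyl groups in ring A are present.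
- Comparison: the chosen route carries more risk in a single step, but it delivers both halogen stereocentres under catalyst control and uses them to set C6.

Key step: step 10

## Route

Step 1
Reactants: 1 tert-butyl(but-3-yn-1-yloxy)dimethylsilane
Product: 2 methyl 5-[(tert-butyldimethylsilyl)oxy]pent-2-ynoate
Conditions: n-BuLi, THF, −78 °C; ClCO2Me, −78 → 0 °C
Reagents that add atoms: methyl chloroformate, COC(=O)Cl
Why: Deprotonation of the terminal alkyne and C-acylation of the acetylide with a chloroformate is a standard ynoate synthesis; the silyl ether is inert.

Step 2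
Reactants: 2 methyl 5-[(tert-butyldimethylsilyl)oxy]pent-2-ynoate
Product: 3 methyl (2Z)-5-[(tert-butyldimethylsilyl)oxy]-3-methylpent-2-enoate
Conditions: Me2CuLi (from CuI and MeLi), THF, −78 °C; MeOH, then aq. NH4Cl, −78 °C
Reagents that add atoms: lithium dimethylcuprate, [Li+].C[Cu-]C
Why: Conjugate addition of a Gilman cuprate to an ynoate is a syn carbometalation; protonation at −78 °C keeps the geometry, so the ester should end cis to the silyloxyethyl chain, which is the (Z)-alkene.

Step 3
Reactants: 3 methyl (2Z)-5-[(tert-butyldimethylsilyl)oxy]-3-methylpent-2-enoate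
Product: 4 (2Z)-5-[(tert-butyldimethylsilyl)oxy]-3-methylpent-2-en-1-ol
Conditions: i-Bu2AlH, CH2Cl2, −78 → 0 °C; aq. potassium sodium tartrate
Reagents that add atoms: none
Why: 1,2-Reduction of the conjugated ester by the aluminium hydride gives the allylic alcohol without touching the alkene geometry or the silyl ether.

Step 4
Reactants: 4 (2Z)-5-[(tert-butyldimethylsilyl)oxy]-3-methylpent-2-en-1-ol
Product: 5 (2S,3S)-2-bromo-5-[(tert-butyldimethylsilyl)oxy]-3-chloro-3-methylpentan-1-ol
Conditions: N-bromosuccinimide, ClTi(OiPr)3, tert-leucine-derived Schiff-base ligand 2,4-di-tert-butyl-6-({[1-hydroxy-3,3-dimethyl-1,1-diphenylbutan-2-yl]imino}methyl)phenol (cat., antipode giving 2S,3S), hexanes, −20 °C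
Reagents that add atoms: N-bromosuccinimide, O=C1CCC(=O)N1Br; chlorotitanium triisopropoxide ClTi(OiPr)3, CC(C)O[Ti](Cl)(OC(C)C)OC(C)C
Why: Catalytic enantioselective bromochlorination of allylic alcohols: the substrate binds tetravalent titanium as its alkoxide inside the chiral Schiff-base complex, the bromonium ion forms on one alkene face, and titanium-bound chloride opens it anti at the tertiary C3. Anti addition to the (Z)-alkene gives the (2S,3S)/(2R,3R) pair and the ligand antipode selects (2S,3S), which sets C2 and C3.

Step 5
Reactants: 5 (2S,3S)-2-bromo-5-[(tert-butyldimethylsilyl)oxy]-3-chloro-3-methylpentan-1-ol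
Product: 6 (2S,3S)-2-bromo-3-chloro-3-methylpentane-1,5-diol
Conditions: HF·pyridine, THF–pyridine, 0 °C → rt
Reagents that add atoms: none
Why: Buffered fluoride desilylation of a primary silyl ether; a basic fluoride source is avoided because a C1 alkoxide would displace the C2 bromide to an epoxide.

Step 6
Reactants: 6 (2S,3S)-2-bromo-3-chloro-3-methylpentane-1,5-diol
Product: 7 (2S,3S)-2-bromo-3-chloro-5-iodo-3-methylpentan-1-ol
Conditions: I2, PPh3, imidazole, CH2Cl2, −20 → 0 °C
Reagents that add atoms: iodine, II
Why: Appel-type iodination of the unhindered C5 hydroxyl; C1–OH is β to bromine and to a fully substituted carbon, so SN2 displacement of its alkoxyphosphonium ion is far slower, and one equivalent of reagent at low temperature should confine the reaction to C5.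

Step 7
Reactants: 7 (2S,3S)-2-bromo-3-chloro-5-iodo-3-methylpentan-1-ol
Product: 8 (2S,3S)-2-bromo-3-chloro-5-iodo-3-methylpentyl trifluoromethanesulfonate
Conditions: Tf2O, 2,6-lutidine, CH2Cl2, −78 °C; used without storage
Reagents that add atoms: trifluoromethanesulfonic anhydride, O=S(=O)(OS(=O)(=O)C(F)(F)F)C(F)(F)F
Why: Sulfonylation of the remaining primary alcohol with triflic anhydride and a hindered pyridine base; the β-bromine makes the triflate less prone to ionise than a simple alkyl triflate.

Step 8
Reactants: 9 4,4-dimethylcyclohexane-1,3-dione
Product: 10 3-methoxy-6,6-dimethylcyclohex-2-en-1-one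
Conditions: HC(OMe)3, MeOH, p-TsOH·H2O (cat.), rt
Reagents that add atoms: trimethyl orthoformate, COC(OC)OC; methanol, CO
Why: Acid-catalysed enol etherification of a 1,3-dione; methanol attacks the carbonyl remote from the gem-dimethyl group, so the vinylogous ester with its ketone next to the quaternary carbon should be the main isomer.

Step 9
Reactants: 10 3-methoxy-6,6-dimethylcyclohex-2-en-1-one
Product: 11 2-methoxy-5,5-dimethylcyclohex-2-ene-1,4-dione
Conditions: Pd(OH)2/C (cat.), t-BuOOH, K2CO3, CH2Cl2, 0 °C → rt
Reagents that add atoms: tert-butyl hydroperoxide, CC(C)(C)OO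
Why: Radical allylic (γ) oxidation of an enone to an ene-dione: the tert-butylperoxyl radical abstracts hydrogen from the only allylic methylene (the future C7) and the mixed peroxide collapses to the ketone.

Step 10
Reactants: 11 2-methoxy-5,5-dimethylcyclohex-2-ene-1,4-dione; 8 (2S,3S)-2-bromo-3-chloro-5-iodo-3-methylpentyl trifluoromethanesulfonate
Product: 13 (2S,3S,6R)-2-bromo-3-chloro-8-methoxy-3,11,11-trimethylspiro[5.5]undec-8-ene-7,10-dione, via C6-monoalkylated triflate 12 (not isolated)
Conditions: LiN(SiMe3)2, THF, −78 °C; 8, DMPU, −78 → −30 °C; KN(SiMe3)2, −78 → 0 °C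
Reagents that add atoms: none
Why: Proposed new method: LiN(SiMe3)2 removes a proton from C6, the only acidic position of 11, and the cross-conjugated lithium enolate is expected to be C-alkylated by the unhindered C5 iodide of 8 to give 12; KN(SiMe3)2 then regenerates the C6 enolate, which displaces the C1 triflate in a 6-exo-tet closure of ring B. The closest known reaction type is the spiroannulation of a ketone enolate with a 1,5-dihalide; it has not been shown with a dielectrophile that carries a secondary bromide β and a tertiary chloride γ to one leaving group. C1 is slowed by the bromine on C2 and the fully substituted C3, so a triflate is placed there and its displacement is left to the intramolecular step; if the triflate were to react first and the iodide close the ring, the same 13 would result. C6 is the only new stereocentre and is set by the chair of the closing C5–C1 tether: bromine on C2 must be equatorial, because only then is it anti to the incoming C6 rather than gauche to it as in a neopentyl-type displacement, and chlorine, being trans, is equatorial too. On the trigonal C6 the bulky quaternary C11 takes the pseudo-equatorial site and the flat C7 enolate carbon the pseudo-axial one, which places C11 cis to bromine as required; the competing closures need an axial C11 or axial halogens with bromine syn-axial to C7. C-alkylation is secured in the closure because attack through the enolate oxygen would need an eight-membered ring, and anchimeric displacement of the triflate by bromine is excluded once C6 occupies the trajectory anti to the C1–O bond. Elimination of triflic acid across C1–C2 or of HCl at C3 by the basic enolate is the main competing path and is held back by low temperature, exact amounts of hindered amide base and the rate advantage of the intramolecular closure.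

Step 11
Reactants: 13 (2S,3S,6R)-2-bromo-3-chloro-8-methoxy-3,11,11-trimethylspiro[5.5]undec-8-ene-7,10-dione
Product: 14 (2S,3S,6S)-2-bromo-3-chloro-8-methoxy-3,11,11-trimethyl-7-methylidenespiro[5.5]undec-8-en-10-one
Conditions: Cp2TiMe2, toluene–THF, 65 °C, dark
Reagents that add atoms: dimethyltitanocene Cp2TiMe2, [Ti+4].[CH3-].[CH3-].c1cc[cH-]c1.c1cc[cH-]c1
Why: Petasis methylenation: Cp2TiMe2 loses methane on heating to give Cp2Ti=CH2, which adds to the carbonyl and cycloreverts to the alkene. The reagent is non-basic, 13 has no enolisable hydrogen, and the C7 ketone should react ahead of the deactivated vinylogous-ester carbonyl at C10.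

Step 12
Reactants: 14 (2S,3S,6S)-2-bromo-3-chloro-8-methoxy-3,11,11-trimethyl-7-methylidenespiro[5.5]undec-8-en-10-one
Product: 15 (2S,3S,6S)-2,10-dibromo-3-chloro-3,11,11-trimethyl-7-methylidenespiro[5.5]undec-9-en-8-one
Conditions: (COBr)2, CH2Cl2, 0 °C → rt
Reagents that add atoms: oxalyl bromide, O=C(Br)C(=O)Br
Why: Vilsmeier-type halogenation of a vinylogous ester: oxalyl bromide acylates the C10 carbonyl oxygen, bromide adds at C10 and expels the oxalate (lost as CO and CO2), and bromide then removes the methyl group from the C8 oxocarbenium ion to give the transposed β-bromo enone. The regiochemistry follows from the position of the methyl ether.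

Step 13
Reactants: 15 (2S,3S,6S)-2,10-dibromo-3-chloro-3,11,11-trimethyl-7-methylidenespiro[5.5]undec-9-en-8-one
Product: 16 (2S,3S,6S,8R)-2,10-dibromo-3-chloro-3,11,11-trimethyl-7-methylidenespiro[5.5]undec-9-en-8-ol
Conditions: (S)-Me-CBS [(S)-1-methyl-3,3-diphenyltetrahydro-1H,3H-pyrrolo[1,2-c][1,3,2]oxazaborole], catecholborane, toluene, −78 °C
Reagents that add atoms: none
Why: Corey–Bakshi–Shibata reduction with catecholborane is 1,2-selective for enones and leaves the alkenes alone. With the fully substituted C7 side as the large group and the C9 methine side as the small one, the (S)-catalyst should deliver hydride to the face that gives (8R), so C8 is set by catalyst control.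

## Compound list

1 | tert-butyl(but-3-yn-1-yloxy)dimethylsilane | C#CCCO[Si](C)(C)C(C)(C)C | starting material
2 | methyl 5-[(tert-butyldimethylsilyl)oxy]pent-2-ynoate | COC(=O)C#CCCO[Si](C)(C)C(C)(C)C | intermediate
3 | methyl (2Z)-5-[(tert-butyldimethylsilyl)oxy]-3-methylpent-2-enoate | COC(=O)/C=C(/C)CCO[Si](C)(C)C(C)(C)C | intermediate
4 | (2Z)-5-[(tert-butyldimethylsilyl)oxy]-3-methylpent-2-en-1-ol | OC/C=C(/C)CCO[Si](C)(C)C(C)(C)C | intermediate
5 | (2S,3S)-2-bromo-5-[(tert-butyldimethylsilyl)oxy]-3-chloro-3-methylpentan-1-ol | CC(C)(C)[Si](C)(C)OCC[C@](C)(Cl)[C@@H](Br)CO | intermediate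
6 | (2S,3S)-2-bromo-3-chloro-3-methylpentane-1,5-diol | OCC[C@](C)(Cl)[C@@H](Br)CO | intermediate
7 | (2S,3S)-2-bromo-3-chloro-5-iodo-3-methylpentan-1-ol | ICC[C@](C)(Cl)[C@@H](Br)CO | intermediate
8 | (2S,3S)-2-bromo-3-chloro-5-iodo-3-methylpentyl trifluoromethanesulfonate | ICC[C@](C)(Cl)[C@@H](Br)COS(=O)(=O)C(F)(F)F | intermediate
9 | 4,4-dimethylcyclohexane-1,3-dione | CC1(C)CCC(=O)CC1=O | starting material
10 | 3-methoxy-6,6-dimethylcyclohex-2-en-1-one | COC1=CC(=O)C(C)(C)CC1 | intermediate
11 | 2-methoxy-5,5-dimethylcyclohex-2-ene-1,4-dione | COC1=CC(=O)C(C)(C)CC1=O | intermediate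
12 | (2S,3S)-2-bromo-3-chloro-5-(3-methoxy-6,6-dimethyl-2,5-dioxocyclohex-3-en-1-yl)-3-methylpentyl trifluoromethanesulfonate, both epimers at the ring carbon (not isolated) | COC1=CC(=O)C(C)(C)C(CC[C@](C)(Cl)[C@@H](Br)COS(=O)(=O)C(F)(F)F)C1=O | intermediate
13 | (2S,3S,6R)-2-bromo-3-chloro-8-methoxy-3,11,11-trimethylspiro[5.5]undec-8-ene-7,10-dione | O=C1C(OC)=CC(=O)C(C)(C)[C@]12CC[C@](C)(Cl)[C@@H](Br)C2 | intermediate
14 | (2S,3S,6S)-2-bromo-3-chloro-8-methoxy-3,11,11-trimethyl-7-methylidenespiro[5.5]undec-8-en-10-one | C=C1C(OC)=CC(=O)C(C)(C)[C@]12CC[C@](C)(Cl)[C@@H](Br)C2 | intermediate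
15 | (2S,3S,6S)-2,10-dibromo-3-chloro-3,11,11-trimethyl-7-methylidenespiro[5.5]undec-9-en-8-one | C=C1C(=O)C=C(Br)C(C)(C)[C@]12CC[C@](C)(Cl)[C@@H](Br)C2 | intermediate
16 | (2S,3S,6S,8R)-2,10-dibromo-3-chloro-3,11,11-trimethyl-7-methylidenespiro[5.5]undec-9-en-8-ol | C=C1[C@H](O)C=C(Br)C(C)(C)[C@]12CC[C@](C)(Cl)[C@@H](Br)C2 | target

## Step count and least certain steps

Total step count: 13. Longest linear sequence: 11 steps (steps 1–7, then 10–13).

**Step 10 (key step).**
- What may go wrong: the enolate or the amide base may act as a base on 8 or 12 and remove the C2 proton with loss of triflate, or eliminate HCl at C3. The enolate of 11 may also condense with itself. Facial control at C6 may be incomplete if a chair with axial halogens competes.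
- Fallback (known enolate alkylations run one at a time, bond order reversed): it sets out from 5 and 11 and returns at 13. Triflation of 5 (Tf2O, 2,6-lutidine, −78 °C) gives (2S,3S)-2-bromo-5-[(tert-butyldimethylsilyl)oxy]-3-chloro-3-methylpentyl trifluoromethanesulfonate F1. The lithium enolate of 11 is alkylated with F1 at −78 °C, which makes the hindered C6–C1 bond first with the most reactive leaving group, and gives 6-{(2S,3S)-2-bromo-5-[(tert-butyldimethylsilyl)oxy]-3-chloro-3-methylpentyl}-2-methoxy-5,5-dimethylcyclohex-2-ene-1,4-dione F2. HF·pyridine gives 6-[(2S,3S)-2-bromo-3-chloro-5-hydroxy-3-methylpentyl]-2-methoxy-5,5-dimethylcyclohex-2-ene-1,4-dione F3. PPh3/I2/imidazole gives 6-[(2S,3S)-2-bromo-3-chloro-5-iodo-3-methylpentyl]-2-methoxy-5,5-dimethylcyclohex-2-ene-1,4-dione F4. KN(SiMe3)2 in THF then closes ring B by 6-exo-tet displacement of the unhindered C5 iodide to 13. In this order the C6–C1–C2 segment is already in place at ring closure, so an axial bromine would meet C7 in a fully developed syn-axial contact.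

**Step 4.**
- What may go wrong: enantio- or regioselectivity may erode on a (Z)-trisubstituted substrate, or the silyl ether oxygen may take part in bromoetherification.
- Fallback: it sets out from 4 and returns at 5. Ligand-free anti bromochlorination (N-bromosuccinimide, ClTi(OiPr)3) gives the racemate, that is 5 together with (2R,3R)-2-bromo-5-[(tert-butyldimethylsilyl)oxy]-3-chloro-3-methylpentan-1-ol F5. Preparative chromatography on a chiral stationary phase delivers 5.

**Step 9.**
- What may go wrong: the radical chain may stall or over-oxidise, or the peroxide may epoxidise the product under the basic conditions.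
- Fallback: it sets out from 10 and returns at 11. C6 of the enone is quaternary, so LiN(i-Pr)2 can only deprotonate the γ-methylene; silylation with Me3SiCl gives [(3-methoxy-6,6-dimethylcyclohexa-1,3-dien-1-yl)oxy]trimethylsilane F6. Vinylogous Rubottom oxidation with m-chloroperbenzoic acid gives 4-hydroxy-3-methoxy-6,6-dimethylcyclohex-2-en-1-one F7, and Dess–Martin oxidation gives 11.

**Step 11.**
- What may go wrong: the hindered C7 carbonyl may react slowly, C10 may be methylenated as well, or trivalent titanium species formed on long heating may reductively remove the vicinal halides.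
- Fallback: it sets out from 13 and returns at 14 by a Peterson olefination. Me3SiCH2Li/CeCl3 adds to C7 at −78 °C to give (2S,3S,6R)-2-bromo-3-chloro-7-hydroxy-8-methoxy-3,11,11-trimethyl-7-[(trimethylsilyl)methyl]spiro[5.5]undec-8-en-10-one F8. KH in THF at 0 °C induces syn elimination to 14.

**Step 12.**
- What may go wrong: bromide may demethylate before it adds at C10, which returns a 1,3-diketone on work-up. Traces of HBr may ionise the C3 chloride or add to the C7 methylidene.
- Fallback: it sets out from 14 and returns at 15. Mild aqueous acid (HCl, THF) hydrolyses the enol ether to (2S,3S,6R)-2-bromo-3-chloro-3,11,11-trimethyl-7-methylidenespiro[5.5]undecane-8,10-dione F9. (COBr)2 with catalytic DMF should convert its fully conjugated enol, in which the C10 carbonyl oxygen is the nucleophilic site, into 15. A regioisomeric bromo enone, if formed, is removed by chromatography.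

**Step 13.**
- What may go wrong: facial discrimination may be weak because both carbonyl substituents are alkenyl, or the α-methylene ketone may undergo 1,4-reduction.
- Fallback: it sets out from 15 and returns at 16. Luche reduction (NaBH4, CeCl3·7H2O, MeOH, −78 °C) under substrate control is followed by chromatographic separation of 16 from (2S,3S,6S,8S)-2,10-dibromo-3-chloro-3,11,11-trimethyl-7-methylidenespiro[5.5]undec-9-en-8-ol F10. F10 is oxidised with MnO2 back to 15 and recycled.

## Further compounds

F1 | step 10 | (2S,3S)-2-bromo-5-[(tert-butyldimethylsilyl)oxy]-3-chloro-3-methylpentyl trifluoromethanesulfonate | CC(C)(C)[Si](C)(C)OCC[C@](C)(Cl)[C@@H](Br)COS(=O)(=O)C(F)(F)F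
F2 | step 10 | 6-{(2S,3S)-2-bromo-5-[(tert-butyldimethylsilyl)oxy]-3-chloro-3-methylpentyl}-2-methoxy-5,5-dimethylcyclohex-2-ene-1,4-dione (both C6 epimers) | COC1=CC(=O)C(C)(C)C(C[C@H](Br)[C@@](C)(Cl)CCO[Si](C)(C)C(C)(C)C)C1=O
F3 | step 10 | 6-[(2S,3S)-2-bromo-3-chloro-5-hydroxy-3-methylpentyl]-2-methoxy-5,5-dimethylcyclohex-2-ene-1,4-dione (both C6 epimers) | COC1=CC(=O)C(C)(C)C(C[C@H](Br)[C@@](C)(Cl)CCO)C1=O
F4 | step 10 | 6-[(2S,3S)-2-bromo-3-chloro-5-iodo-3-methylpentyl]-2-methoxy-5,5-dimethylcyclohex-2-ene-1,4-dione (both C6 epimers) | COC1=CC(=O)C(C)(C)C(C[C@H](Br)[C@@](C)(Cl)CCI)C1=O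
F5 | step 4 | (2R,3R)-2-bromo-5-[(tert-butyldimethylsilyl)oxy]-3-chloro-3-methylpentan-1-ol | CC(C)(C)[Si](C)(C)OCC[C@@](C)(Cl)[C@H](Br)CO
F6 | step 9 | [(3-methoxy-6,6-dimethylcyclohexa-1,3-dien-1-yl)oxy]trimethylsilane | COC1=CCC(C)(C)C(O[Si](C)(C)C)=C1
F7 | step 9 | 4-hydroxy-3-methoxy-6,6-dimethylcyclohex-2-en-1-one (racemic) | COC1=CC(=O)C(C)(C)CC1O
F8 | step 11 | (2S,3S,6R)-2-bromo-3-chloro-7-hydroxy-8-methoxy-3,11,11-trimethyl-7-[(trimethylsilyl)methyl]spiro[5.5]undec-8-en-10-one (both C7 epimers) | C[Si](C)(C)CC1(O)C(OC)=CC(=O)C(C)(C)[C@]12CC[C@](C)(Cl)[C@@H](Br)C2
F9 | step 12 | (2S,3S,6R)-2-bromo-3-chloro-3,11,11-trimethyl-7-methylidenespiro[5.5]undecane-8,10-dione | C=C1C(=O)CC(=O)C(C)(C)[C@]12CC[C@](C)(Cl)[C@@H](Br)C2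
F10 | step 13 | (2S,3S,6S,8S)-2,10-dibromo-3-chloro-3,11,11-trimethyl-7-methylidenespiro[5.5]undec-9-en-8-ol | C=C1[C@@H](O)C=C(Br)C(C)(C)[C@]12CC[C@](C)(Cl)[C@@H](Br)C2
A1 | alternative 1 | (6S,10S)-chamigra-2,7(14)-dien-10-ol | C=C1CC[C@H](O)C(C)(C)[C@]12CCC(C)=CC2
A2 | alternative 1 | (3S)-2,2-dimethyl-3-[(3Z)-3-(4-methylcyclohex-3-en-1-ylidene)butyl]oxirane | CC1=CC/C(=C(/C)CC[C@@H]2OC2(C)C)CC1
A3 | alternative 2 | triethyl{[(6S,8R)-10,10-(ethylenedioxy)-11,11-dimethyl-7-methylidenespiro[5.5]undec-1-en-8-yl]oxy}silane | C=C1[C@H](O[Si](CC)(CC)CC)CC2(OCCO2)C(C)(C)[C@@]13C=CCCC3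
A4 | alternative 2 | 2-(2-{2-[(1S)-1-ethynylcyclohex-2-en-1-yl]propan-2-yl}-1,3-dioxolan-2-yl)acetaldehyde | C#C[C@@]1(C(C)(C)C2(OCCO2)CC=O)C=CCCC1
A5 | alternative 3 | (6R)-8-methoxy-11,11-dimethylspiro[5.5]undeca-1,8-diene-3,7,10-trione | O=C1C(OC)=CC(=O)C(C)(C)[C@]12CCC(=O)C=C2
A6 | alternative 3 | 3-methoxy-6,6-dimethyl-2,5-dioxocyclohex-3-ene-1-carbaldehyde (enolised, ring stereocentre not defined) | O=CC1C(=O)C(OC)=CC(=O)C1(C)C
A7 | alternative 3 | but-3-en-2-one | CC(=O)C=C
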